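**Retrosynthetic overview**

1. The target is methyl (4S,5R,10S)-15-acetoxylabda-8,13E-dien-19-oate. The plan rests on ring A (C1–C5, C10) carrying the substitution pattern of 2,3-dimethylbenzoic acid (carboxyl carbon C19 on C4, ortho methyl carbon = C6 on C5, meta methyl = C20 on C10), with C7–C15 being a geranyl unit functionalised at its C8.
2. Last disconnection: C9–C10, which opens ring B to the monocyclic triene 18 with a tetrasubstituted C5=C10 alkene (proton-initiated cation–olefin monocyclisation; C5 and C10 are set from C4).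
3. 18 goes back to benzamide 11 by Birch reductive methylation on a chiral pyrrolidine amide (sets C4), hydrogenation of C2=C3 and exchange of the amide for the methyl ester.
4. 11 is disconnected at C6–C7: lateral lithiation of benzamide 9 and alkylation with the 8-bromogeranyl silyl ether 5, made from geraniol.
5. Ring order: ring A enters as the arene and is dearomatised; ring B is closed last.

Key step: step 11

Assumption: with the (S)-auxiliary 7 the enolate of an ortho-alkyl benzamide is taken to accept MeI on the face that gives (S)-C4; if step 6 shows the opposite sense, the (R)-enantiomer of 7 is used from step 4 on and nothing else changes.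

**Route**

Step 1
Reactants: 1 geraniol
Product: 2 geranyl tert-butyldimethylsilyl ether
Conditions: TBSCl, imidazole, DMF, 0 °C to rt
Reagents that add atoms: tert-butyldimethylsilyl chloride, CC(C)(C)[Si](C)(C)Cl
Why: Imidazole-mediated silylation of the primary allylic alcohol masks O15 for the organolithium and dissolving-metal steps; no stereocentre is formed.

Step 2
Reactants: 2 geranyl tert-butyldimethylsilyl ether
Product: 3 (2E,6E)-8-(tert-butyldimethylsilyloxy)-2,6-dimethylocta-2,6-dien-1-ol
Conditions: SeO2 (0.1 equiv), t-BuOOH (3 equiv), salicylic acid (0.1 equiv), CH2Cl2, 0 °C to rt; stopped at partial conversion, 2 recycled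
Reagents that add atoms: tert-butyl hydroperoxide, CC(C)(C)OO (oxygen atom, transferred through catalytic SeO2)
Why: SeO2 allylic oxidation (ene reaction, then [2,3]-sigmatropic shift) should attack the more electron-rich distal trisubstituted alkene at its E-methyl group and give the E-allylic alcohol, the alkene next to the silyl ether being deactivated.

Step 3
Reactants: 3 (2E,6E)-8-(tert-butyldimethylsilyloxy)-2,6-dimethylocta-2,6-dien-1-ol
Product: 5 (2E,6E)-8-bromo-1-(tert-butyldimethylsilyloxy)-3,7-dimethylocta-2,6-diene, via allylic mesylate 4 (not isolated)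
Conditions: MsCl, Et3N, THF, −40 °C; then LiBr, THF, −40 to 0 °C
Reagents that add atoms: lithium bromide, [Li+].[Br-]
Why: Mesylation and SN2 displacement by bromide at the primary allylic carbon should proceed without allylic transposition or loss of the E geometry, and the silyl ether is not touched.

Step 4
Reactants: 6 2,3-dimethylbenzoic acid; 7 (S)-2-(methoxymethyl)pyrrolidine
Product: 9 (S)-1-(2,3-dimethylbenzoyl)-2-(methoxymethyl)pyrrolidine, via 2,3-dimethylbenzoyl chloride 8 (not isolated)
Conditions: (COCl)2, DMF (cat.), CH2Cl2, 0 °C to rt, evaporate; then 7, Et3N, CH2Cl2, 0 °C to rt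
Reagents that add atoms: none
Why: Acid chloride formation and acylation of the secondary amine install the chiral tertiary amide that later directs both the lateral lithiation and the facial course of the Birch alkylation.

Step 5
Reactants: 9 (S)-1-(2,3-dimethylbenzoyl)-2-(methoxymethyl)pyrrolidine; 5 (2E,6E)-8-bromo-1-(tert-butyldimethylsilyloxy)-3,7-dimethylocta-2,6-diene
Product: 11 (S)-2-(methoxymethyl)pyrrolidine amide of 3-methyl-2-[(3E,7E)-9-(tert-butyldimethylsilyloxy)-3,7-dimethylnona-3,7-dien-1-yl]benzoic acid, via benzylic lithium species 10 (not isolated)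
Conditions: LiN(iPr)2 (1.1 equiv), THF, −78 °C; then 5, −78 to −40 °C
Reagents that add atoms: none
Why: Amide-directed lateral lithiation of a tertiary ortho-toluamide deprotonates only the ortho methyl (the future C6), and SN2 alkylation of this benzylic anion with the primary allylic bromide forms C6–C7 with both E alkenes intact.

Step 6
Reactants: 11 (S)-2-(methoxymethyl)pyrrolidine amide of 3-methyl-2-[(3E,7E)-9-(tert-butyldimethylsilyloxy)-3,7-dimethylnona-3,7-dien-1-yl]benzoic acid
Product: 13 (S)-2-(methoxymethyl)pyrrolidine amide of (1S)-1,3-dimethyl-2-[(3E,7E)-9-(tert-butyldimethylsilyloxy)-3,7-dimethylnona-3,7-dien-1-yl]cyclohexa-2,5-diene-1-carboxylic acid, via potassium amide enolate 12 (not isolated)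
Conditions: K (2.3 equiv), t-BuOH (1.0 equiv), NH3/THF, −78 °C; piperylene; then MeI (3 equiv), −78 °C; NH4Cl
Reagents that add atoms: iodomethane, CI
Why: Birch reductive alkylation: the benzamide takes up two electrons and one proton at the para carbon (C1), and the resulting cross-conjugated potassium enolate, held by the methoxymethyl arm of the auxiliary, should be methylated at the ipso carbon from one face, setting C4 as (S); the isolated trisubstituted alkenes are not reduced.

Step 7
Reactants: 13 (S)-2-(methoxymethyl)pyrrolidine amide of (1S)-1,3-dimethyl-2-[(3E,7E)-9-(tert-butyldimethylsilyloxy)-3,7-dimethylnona-3,7-dien-1-yl]cyclohexa-2,5-diene-1-carboxylic acid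
Product: 14 (S)-2-(methoxymethyl)pyrrolidine amide of (1S)-1,3-dimethyl-2-[(3E,7E)-9-(tert-butyldimethylsilyloxy)-3,7-dimethylnona-3,7-dien-1-yl]cyclohex-2-ene-1-carboxylic acid
Conditions: H2 (1–3 atm), RhCl(PPh3)3 (5 mol %), benzene, rt
Reagents that add atoms: none
Why: Homogeneous hydrogenation with this bulky rhodium catalyst should reduce only the cis-disubstituted C2=C3 alkene and leave the tri- and tetrasubstituted alkenes, which also removes the bis-allylic CH2 of the Birch product before any acid is used.

Step 8
Reactants: 14 (S)-2-(methoxymethyl)pyrrolidine amide of (1S)-1,3-dimethyl-2-[(3E,7E)-9-(tert-butyldimethylsilyloxy)-3,7-dimethylnona-3,7-dien-1-yl]cyclohex-2-ene-1-carboxylic acid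
Product: 16 methyl (1S)-1,3-dimethyl-2-[(3E,7E)-9-(tert-butyldimethylsilyloxy)-3,7-dimethylnona-3,7-dien-1-yl]cyclohex-2-ene-1-carboxylate, via O-methyl imidatonium tetrafluoroborate 15 (not isolated)
Conditions: Me3OBF4 (3 equiv), 2,6-di-tert-butylpyridine (0.5 equiv), CH2Cl2, rt; then pH 7 sodium phosphate buffer, THF, rt
Reagents that add atoms: trimethyloxonium tetrafluoroborate, C[O+](C)C.F[B-](F)(F)F; water, O
Why: O-Methylation of the tertiary amide takes place at the exposed carbonyl oxygen despite the quaternary neighbour, and hydrolysis of the imidatonium salt at neutral pH expels the protonated amine, so the hindered amide is converted into the methyl ester without touching C4.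

Step 9
Reactants: 16 methyl (1S)-1,3-dimethyl-2-[(3E,7E)-9-(tert-butyldimethylsilyloxy)-3,7-dimethylnona-3,7-dien-1-yl]cyclohex-2-ene-1-carboxylate
Product: 17 methyl (1S)-2-[(3E,7E)-9-hydroxy-3,7-dimethylnona-3,7-dien-1-yl]-1,3-dimethylcyclohex-2-ene-1-carboxylate
Conditions: TBAF, THF, 0 °C to rt
Reagents that add atoms: none
Why: Fluoride-induced Si–O cleavage frees the primary allylic alcohol, while the neopentyl-type methyl ester is too hindered to be attacked.

Step 10
Reactants: 17 methyl (1S)-2-[(3E,7E)-9-hydroxy-3,7-dimethylnona-3,7-dien-1-yl]-1,3-dimethylcyclohex-2-ene-1-carboxylate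
Product: 18 methyl (1S)-2-[(3E,7E)-9-acetoxy-3,7-dimethylnona-3,7-dien-1-yl]-1,3-dimethylcyclohex-2-ene-1-carboxylate
Conditions: Ac2O, pyridine, DMAP (cat.), CH2Cl2, 0 °C to rt
Reagents that add atoms: acetic anhydride, CC(=O)OC(C)=O
Why: DMAP-catalysed acetylation of the primary alcohol installs the C15 acetate of the target, which also lowers the nucleophilicity of the C13=C14 alkene for the next step.

Step 11
Reactants: 18 methyl (1S)-2-[(3E,7E)-9-acetoxy-3,7-dimethylnona-3,7-dien-1-yl]-1,3-dimethylcyclohex-2-ene-1-carboxylate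
Product: 19 methyl (4S,5R,10S)-15-acetoxylabda-8,13E-dien-19-oate
Conditions: SnCl4 (2.5 equiv), 2-methoxyphenol (1.1 equiv), CH2Cl2, −78 to −40 °C; Et3N, then aq. NaHCO3; chromatography on AgNO3-impregnated silica
Reagents that add atoms: none
Why: The SnCl4-activated phenol (a Lewis acid-assisted Brønsted acid) protonates the most electron-rich alkene, the tetrasubstituted C5=C10, at C5 because the alternative C5 cation would sit next to the ester-bearing quaternary C4; the tertiary C10 cation is captured by C9 of the C8=C9 alkene (new C9–C10 bond) and the resulting tertiary C8 cation loses H9 to leave the C8=C9 alkene. The closest known reaction type is the acid-induced cation–olefin cyclisation of 2-(alkenylethyl)- and 2-(arylethyl)-1,3-dimethylcyclohexenes to trans-decalins with an angular methyl group. Ring B (C5–C6–C7–C8–C9–C10) closes 6-endo-trig with respect to C8=C9 through a chair-like transition state. C5 and C10 are both set under substrate control by C4: the C6 tether and the incoming C9 are trans-diequatorial on ring A, so H5 and C9 end up on the same face and the C10 methyl becomes axial (trans-fusion), and of the two C4 substituents the CO2Me rather than the CH3 takes the axial site syn to that methyl because it costs less 1,3-diaxial strain and its carbonyl oxygen can stabilise the C10 cation from that face, which gives (5R,10S). The step needs initiation at the ring alkene only, proton loss toward C9 and no capture of the C8 cation by C14; these are served by the higher basicity of the tetrasubstituted alkene, by the SnCl4-complexed allylic acetate that deactivates C13=C14, and by a non-superacidic medium whose counter-ion removes a proton quickly, loss of H9 giving the most substituted alkene. Isomers from loss of H7 or of a C8-methyl proton are the expected minor products and are removed on the AgNO3-impregnated silica.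

**Compound list**

1 | geraniol | CC(C)=CCC/C(C)=C/CO | starting material
2 | geranyl tert-butyldimethylsilyl ether | CC(C)=CCC/C(C)=C/CO[Si](C)(C)C(C)(C)C | intermediate
3 | (2E,6E)-8-(tert-butyldimethylsilyloxy)-2,6-dimethylocta-2,6-dien-1-ol | OC/C(C)=C/CC/C(C)=C/CO[Si](C)(C)C(C)(C)C | intermediate
4 | methanesulfonate of 3 (not isolated) | CS(=O)(=O)OC/C(C)=C/CC/C(C)=C/CO[Si](C)(C)C(C)(C)C | intermediate
5 | (2E,6E)-8-bromo-1-(tert-butyldimethylsilyloxy)-3,7-dimethylocta-2,6-diene | BrC/C(C)=C/CC/C(C)=C/CO[Si](C)(C)C(C)(C)C | intermediate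
6 | 2,3-dimethylbenzoic acid | Cc1cccc(C(=O)O)c1C | starting material
7 | (S)-2-(methoxymethyl)pyrrolidine (chiral auxiliary) | COC[C@@H]1CCCN1 | starting material
8 | 2,3-dimethylbenzoyl chloride (not isolated) | Cc1cccc(C(=O)Cl)c1C | intermediate
9 | (S)-1-(2,3-dimethylbenzoyl)-2-(methoxymethyl)pyrrolidine | Cc1cccc(C(=O)N2CCC[C@H]2COC)c1C | intermediate
10 | benzylic lithium species of 9, lithium on the ortho CH2 (not isolated) | [Li]Cc1c(C)cccc1C(=O)N1CCC[C@H]1COC | intermediate
11 | (S)-2-(methoxymethyl)pyrrolidine amide of 3-methyl-2-[(3E,7E)-9-(tert-butyldimethylsilyloxy)-3,7-dimethylnona-3,7-dien-1-yl]benzoic acid | COC[C@@H]1CCCN1C(=O)c1cccc(C)c1CC/C(C)=C/CC/C(C)=C/CO[Si](C)(C)C(C)(C)C | intermediate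
12 | potassium amide enolate from Birch reduction of 11, cross-conjugated cyclohexa-2,5-dienylidene (not isolated) | [K+].[O-]C(N1CCC[C@H]1COC)=C1C=CCC(C)=C1CC/C(C)=C/CC/C(C)=C/CO[Si](C)(C)C(C)(C)C | intermediate
13 | (S)-2-(methoxymethyl)pyrrolidine amide of (1S)-1,3-dimethyl-2-[(3E,7E)-9-(tert-butyldimethylsilyloxy)-3,7-dimethylnona-3,7-dien-1-yl]cyclohexa-2,5-diene-1-carboxylic acid | COC[C@@H]1CCCN1C(=O)[C@@]2(C)C=CCC(C)=C2CC/C(C)=C/CC/C(C)=C/CO[Si](C)(C)C(C)(C)C | intermediate
14 | (S)-2-(methoxymethyl)pyrrolidine amide of (1S)-1,3-dimethyl-2-[(3E,7E)-9-(tert-butyldimethylsilyloxy)-3,7-dimethylnona-3,7-dien-1-yl]cyclohex-2-ene-1-carboxylic acid | COC[C@@H]1CCCN1C(=O)[C@@]2(C)CCCC(C)=C2CC/C(C)=C/CC/C(C)=C/CO[Si](C)(C)C(C)(C)C | intermediate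
15 | O-methyl imidatonium tetrafluoroborate of 14 (not isolated) | COC(=[N+]1CCC[C@H]1COC)[C@@]2(C)CCCC(C)=C2CC/C(C)=C/CC/C(C)=C/CO[Si](C)(C)C(C)(C)C.F[B-](F)(F)F | intermediate
16 | methyl (1S)-1,3-dimethyl-2-[(3E,7E)-9-(tert-butyldimethylsilyloxy)-3,7-dimethylnona-3,7-dien-1-yl]cyclohex-2-ene-1-carboxylate | COC(=O)[C@@]1(C)CCCC(C)=C1CC/C(C)=C/CC/C(C)=C/CO[Si](C)(C)C(C)(C)C | intermediate
17 | methyl (1S)-2-[(3E,7E)-9-hydroxy-3,7-dimethylnona-3,7-dien-1-yl]-1,3-dimethylcyclohex-2-ene-1-carboxylate | COC(=O)[C@@]1(C)CCCC(C)=C1CC/C(C)=C/CC/C(C)=C/CO | intermediate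
18 | methyl (1S)-2-[(3E,7E)-9-acetoxy-3,7-dimethylnona-3,7-dien-1-yl]-1,3-dimethylcyclohex-2-ene-1-carboxylate (cyclisation precursor) | COC(=O)[C@@]1(C)CCCC(C)=C1CC/C(C)=C/CC/C(C)=C/COC(C)=O | intermediate
19 | methyl (4S,5R,10S)-15-acetoxylabda-8,13E-dien-19-oate, i.e. methyl (1S,4aS,8aR)-5-[(3E)-5-acetoxy-3-methylpent-3-en-1-yl]-1,4a,6-trimethyl-1,2,3,4,4a,7,8,8a-octahydronaphthalene-1-carboxylate | COC(=O)[C@@]1(C)CCC[C@]2(C)C(CC/C(C)=C/COC(C)=O)=C(C)CC[C@@H]12 | target

**Step count**

Total step count: 11.
Longest linear sequence: 10 steps (from 1 to 19 through steps 1–3 and 5–11; the benzoic acid branch is 8 steps).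

**Steps most likely to fail**

Step 11. The C8 cation may lose a proton from C7 or from its methyl group instead of from C9, may be captured by C14 to start a third ring, and the face selection relative to C4 may be incomplete. The fallback sets out from 18 and comes back at 19; it separates the termination from the ring closure. Compound 18 is cyclised as in step 11 with an early quench, which should leave as main side products the C7 alkene isomer methyl 15-acetoxylabda-7,13E-dien-19-oate F1 and the exocyclic isomer methyl 15-acetoxylabda-8(17),13E-dien-19-oate F2. These are separated from 19 on AgNO3-impregnated silica and each is stirred with a sulfonic acid resin in CH2Cl2 at room temperature. Reversible protonation at C7 or at the exocyclic carbon regenerates the C8 cation under conditions in which the medium removes a proton quickly, so the material should drain into the thermodynamically preferred tetrasubstituted alkene 19; the remainder is recycled.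

Step 6. The dissolving metal may cleave the allylic C15–O bond of the silyl ether, and the facial selectivity of the methylation may be incomplete. The fallback sets out from 11 and comes back at 18. The silyl ether is removed first (TBAF, THF) to give the hydroxy benzamide F3. F3 is reduced with K (2.2 equiv) in NH3/THF at −78 °C without added alcohol, its own hydroxyl serving as the single proton source, which should give the dipotassium alkoxide enolate F4. An allylic alkoxide is not cleaved by the metal, and MeI (1.1 equiv) at −78 °C should methylate the enolate carbon much faster than the alkoxide, giving the hydroxy cyclohexadiene amide F5; a minor diastereomer at C4 would be removed here by chromatography. Acetylation (Ac2O, pyridine, DMAP) gives the acetoxy cyclohexadiene amide F6, hydrogenation as in step 7 gives the acetoxy cyclohexene amide F7, and O-methylation as in step 8 gives the imidatonium salt F8, whose hydrolysis delivers 18 directly. Steps 9 and 10 then fall away.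

Step 8. Attack of water at the very hindered imidate carbon may be slower than loss of the O-methyl group, which returns the amide, or the O-methylation itself may stall. The fallback sets out from 14 and comes back at 16; it detaches the auxiliary reductively. LiH2NBH3 in THF (0 °C to rt) should reduce the tertiary amide to the neopentyl alcohol F9 with release of the auxiliary. Dess–Martin periodinane gives the aldehyde F10, which cannot epimerise because C4 is quaternary. NaClO2/NaH2PO4 with 2-methyl-2-butene gives the carboxylic acid F11, and Me3SiCHN2 in MeOH/toluene gives the methyl ester 16.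

**Further compounds**

F1 | step 11 | methyl 15-acetoxylabda-7,13E-dien-19-oate (9α-H) | COC(=O)[C@@]1(C)CCC[C@]2(C)[C@@H](CC/C(C)=C/COC(C)=O)C(C)=CC[C@@H]12
F2 | step 11 | methyl 15-acetoxylabda-8(17),13E-dien-19-oate (9α-H) | COC(=O)[C@@]1(C)CCC[C@]2(C)[C@@H](CC/C(C)=C/COC(C)=O)C(=C)CC[C@@H]12
F3 | step 6 | (S)-2-(methoxymethyl)pyrrolidine amide of 2-[(3E,7E)-9-hydroxy-3,7-dimethylnona-3,7-dien-1-yl]-3-methylbenzoic acid | COC[C@@H]1CCCN1C(=O)c1cccc(C)c1CC/C(C)=C/CC/C(C)=C/CO
F4 | step 6 | dipotassium alkoxide enolate from Birch reduction of F3 | [K+].[K+].[O-]C(N1CCC[C@H]1COC)=C1C=CCC(C)=C1CC/C(C)=C/CC/C(C)=C/C[O-]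
F5 | step 6 | (S)-2-(methoxymethyl)pyrrolidine amide of (1S)-2-[(3E,7E)-9-hydroxy-3,7-dimethylnona-3,7-dien-1-yl]-1,3-dimethylcyclohexa-2,5-diene-1-carboxylic acid | COC[C@@H]1CCCN1C(=O)[C@@]2(C)C=CCC(C)=C2CC/C(C)=C/CC/C(C)=C/CO
F6 | step 6 | (S)-2-(methoxymethyl)pyrrolidine amide of (1S)-2-[(3E,7E)-9-acetoxy-3,7-dimethylnona-3,7-dien-1-yl]-1,3-dimethylcyclohexa-2,5-diene-1-carboxylic acid | COC[C@@H]1CCCN1C(=O)[C@@]2(C)C=CCC(C)=C2CC/C(C)=C/CC/C(C)=C/COC(C)=O
F7 | step 6 | (S)-2-(methoxymethyl)pyrrolidine amide of (1S)-2-[(3E,7E)-9-acetoxy-3,7-dimethylnona-3,7-dien-1-yl]-1,3-dimethylcyclohex-2-ene-1-carboxylic acid | COC[C@@H]1CCCN1C(=O)[C@@]2(C)CCCC(C)=C2CC/C(C)=C/CC/C(C)=C/COC(C)=O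
F8 | step 6 | O-methyl imidatonium tetrafluoroborate of F7 | COC(=[N+]1CCC[C@H]1COC)[C@@]2(C)CCCC(C)=C2CC/C(C)=C/CC/C(C)=C/COC(C)=O.F[B-](F)(F)F
F9 | step 8 | [(1S)-1,3-dimethyl-2-[(3E,7E)-9-(tert-butyldimethylsilyloxy)-3,7-dimethylnona-3,7-dien-1-yl]cyclohex-2-en-1-yl]methanol | OC[C@@]1(C)CCCC(C)=C1CC/C(C)=C/CC/C(C)=C/CO[Si](C)(C)C(C)(C)C
F10 | step 8 | (1S)-1,3-dimethyl-2-[(3E,7E)-9-(tert-butyldimethylsilyloxy)-3,7-dimethylnona-3,7-dien-1-yl]cyclohex-2-ene-1-carbaldehyde | O=C[C@@]1(C)CCCC(C)=C1CC/C(C)=C/CC/C(C)=C/CO[Si](C)(C)C(C)(C)C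
F11 | step 8 | (1S)-1,3-dimethyl-2-[(3E,7E)-9-(tert-butyldimethylsilyloxy)-3,7-dimethylnona-3,7-dien-1-yl]cyclohex-2-ene-1-carboxylic acid | OC(=O)[C@@]1(C)CCCC(C)=C1CC/C(C)=C/CC/C(C)=C/CO[Si](C)(C)C(C)(C)C
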